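**Retrosynthetic overview**
1. Target 28 ⇐ bis-silyl diacetate 27 (oxidative desilylation) ⇐ formyl enol lactone 25 (double reductive acetylation sets C2 and installs both acetates).
2. 25 ⇐ bicyclic dienoic acid 23 + malonaldehyde enolate 20 (Michael addition–lactonization sets C4 and C3; the pyran ring is made last).
3. 23 ⇐ triene acid 22 (ring-closing metathesis closes the seven-membered ring) ⇐ aldehyde 11 + phosphono acid 17 (Horner–Wadsworth–Emmons union of fragments A and B).
4. 11 ⇐ lactone 8 ⇐ prochiral diazoacetate 7 (desymmetrizing cyclopropanation sets C10/C11); 17 from 2-methylidenepropane-1,3-diol; 20 from 3-(dimethylamino)acrolein.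
5. Ring order: cyclopropane → seven-membered carbocycle → dihydropyran.

Atom labels used below: O1, C2 (acetal CH), C3 and C4 (ring-fusion CH), C5 (=C bearing C5'H2), C6 (=CH–O), C7 (=C bearing C7'), C8 (=CH), C9 (C=O), C10 and C11 (cyclopropane CH), C12 (CMe2). Target = (2S,3R,4R,10S,11R); H2, H3 and H4 are mutually cis and lie on the face of the CMe2 bridge.

Assumption: lactone 8 is drawn as the 4-exo isomer (C9 = S); C9 becomes the ketone in step 17, so its epimer would converge on the same target.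

**Fragment A (steps 1–6)**

Step 1
Reactants: 1 3-methylbut-2-enal; 2 (2-methylprop-1-en-1-yl)magnesium bromide
Product: 3 2,6-dimethylhepta-2,5-dien-4-ol
Conditions: THF, −78 → 0 °C; then H2O
Reagents that add atoms: none
Why: 1,2-Grignard addition to the enal gives the symmetric (prochiral) bis-allylic carbinol, with no stereocentre yet.

Step 2
Reactants: 3 2,6-dimethylhepta-2,5-dien-4-ol; 4 diketene
Product: 5 2,6-dimethylhepta-2,5-dien-4-yl 3-oxobutanoate
Conditions: DMAP (5 mol %), Et2O, 0 °C → rt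
Reagents that add atoms: none
Why: Nucleophile-catalysed ring opening of diketene acetoacetylates the ionisation-prone carbinol under neutral conditions.

Step 3
Reactants: 5 2,6-dimethylhepta-2,5-dien-4-yl 3-oxobutanoate
Product: 7 2,6-dimethylhepta-2,5-dien-4-yl diazoacetate, via diazoacetoacetate 6 (not isolated)
Conditions: MsN3, Et3N, MeCN, rt; then aq. LiOH, rt
Reagents that add atoms: methanesulfonyl azide CS(=O)(=O)N=[N+]=[N-]
Why: Regitz diazo transfer to the active methylene followed by hydroxide deacetylation (retro-Claisen) gives the diazoacetate under basic conditions that the bis-allylic ester tolerates.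

Step 4
Reactants: 7 2,6-dimethylhepta-2,5-dien-4-yl diazoacetate
Product: 8 (1R,4S,5S)-6,6-dimethyl-4-(2-methylprop-1-en-1-yl)-3-oxabicyclo[3.1.0]hexan-2-one
Conditions: Rh2(5R-MEPY)4 (1 mol %; MEPY = methyl 2-oxopyrrolidine-5-carboxylate), CH2Cl2, reflux, slow addition of 7
Reagents that add atoms: none
Why: Intramolecular carbenoid cyclopropanation in which the chiral divalent-rhodium carboxamidate selects one of the two enantiotopic trisubstituted alkenes and one face, setting C10 and C11 (and the transient C9 centre) in the sense this catalyst gives with 3-methylbut-2-enyl diazoacetate, the spare isobutenyl group going exo.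

Step 5
Reactants: 8 (1R,4S,5S)-6,6-dimethyl-4-(2-methylprop-1-en-1-yl)-3-oxabicyclo[3.1.0]hexan-2-one
Product: 10 (1R,3S)-N-methoxy-N,2,2-trimethyl-3-[(1S)-3-methyl-1-(triethylsilyloxy)but-2-en-1-yl]cyclopropane-1-carboxamide, via chloromagnesium alkoxide 9 (not isolated)
Conditions: MeNH(OMe)·HCl, i-PrMgCl, THF, −20 → 0 °C; then Et3SiCl, imidazole, 0 °C → rt
Reagents that add atoms: N,O-dimethylhydroxylamine hydrochloride CNOC.Cl; chlorotriethylsilane CC[Si](Cl)(CC)CC
Why: Magnesium-amide aminolysis opens the lactone to the Weinreb amide and the released alkoxide is silylated in the same flask so it cannot relactonize; no stereocentre is touched.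

Step 6
Reactants: 10 (1R,3S)-N-methoxy-N,2,2-trimethyl-3-[(1S)-3-methyl-1-(triethylsilyloxy)but-2-en-1-yl]cyclopropane-1-carboxamide
Product: 11 (1R,3S)-2,2-dimethyl-3-[(1S)-3-methyl-1-(triethylsilyloxy)but-2-en-1-yl]cyclopropane-1-carbaldehyde
Conditions: i-Bu2AlH, THF, −78 °C; then aq. potassium sodium tartrate
Reagents that add atoms: none
Why: Weinreb amide reduction stops at the chelated tetrahedral intermediate and releases the aldehyde on work-up, the cis-cyclopropane being preserved at low temperature.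

**Fragment B (steps 7–10)**

Step 7
Reactants: 12 2-methylidenepropane-1,3-diol
Product: 13 2-[(triethylsilyloxy)methyl]prop-2-en-1-ol
Conditions: Et3SiCl (1 equiv), imidazole, CH2Cl2, 0 °C (12 in three-fold excess)
Reagents that add atoms: chlorotriethylsilane CC[Si](Cl)(CC)CC
Why: Statistical monosilylation of the symmetric diol, with excess diol recovered.

Step 8
Reactants: 13 2-[(triethylsilyloxy)methyl]prop-2-en-1-ol
Product: 14 [2-(bromomethyl)prop-2-en-1-yl]oxy(triethyl)silane
Conditions: CBr4, PPh3, CH2Cl2, 0 °C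
Reagents that add atoms: carbon tetrabromide BrC(Br)(Br)Br
Why: Appel bromination of the primary allylic alcohol under neutral conditions.

Step 9
Reactants: 14 [2-(bromomethyl)prop-2-en-1-yl]oxy(triethyl)silane
Product: 15 diethyl {2-[(triethylsilyloxy)methyl]prop-2-en-1-yl}phosphonate
Conditions: P(OEt)3 (neat), 110 °C
Reagents that add atoms: triethyl phosphite CCOP(OCC)OCC
Why: Michaelis–Arbuzov reaction of the allylic bromide (SN2 and SN2' give the same product).

Step 10
Reactants: 15 diethyl {2-[(triethylsilyloxy)methyl]prop-2-en-1-yl}phosphonate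
Product: 17 2-(diethoxyphosphoryl)-3-[(triethylsilyloxy)methyl]but-3-enoic acid (racemic), via lithiated phosphonate 16 (not isolated)
Conditions: LiN(i-Pr)2 (2.1 equiv), THF, −78 °C; CO2; then AcOH, pH 4 work-up
Reagents that add atoms: carbon dioxide O=C=O
Why: The α-lithiated allylic phosphonate is carboxylated at the α-carbon by the hard electrophile CO2; the new centre is lost in step 13.

**Fragment C (steps 11–12)**

Step 11
Reactants: 18 (E)-3-(dimethylamino)prop-2-enal
Product: 19 sodium (E)-3-oxoprop-1-en-1-olate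
Conditions: NaOH (1 equiv), H2O, 70 °C; evaporate
Reagents that add atoms: sodium hydroxide [Na+].[OH-]
Why: Addition–elimination hydrolysis of the vinylogous amide gives the malonaldehyde enolate.

Step 12
Reactants: 19 sodium (E)-3-oxoprop-1-en-1-olate
Product: 20 tetrabutylammonium (E)-3-oxoprop-1-en-1-olate
Conditions: Bu4NCl, H2O/CH2Cl2, rt; dry the organic phase
Reagents that add atoms: tetrabutylammonium chloride CCCC[N+](CCCC)(CCCC)CCCC.[Cl-]
Why: Ion metathesis into the organic phase gives a CH2Cl2-soluble enolate for the annulation.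

**Union and endgame (steps 13–17)**

Step 13
Reactants: 17 2-(diethoxyphosphoryl)-3-[(triethylsilyloxy)methyl]but-3-enoic acid; 11 (1R,3S)-2,2-dimethyl-3-[(1S)-3-methyl-1-(triethylsilyloxy)but-2-en-1-yl]cyclopropane-1-carbaldehyde
Product: 22 (2E)-3-{(1R,3S)-2,2-dimethyl-3-[(1S)-3-methyl-1-(triethylsilyloxy)but-2-en-1-yl]cyclopropyl}-2-[3-(triethylsilyloxy)prop-1-en-2-yl]prop-2-enoic acid, via dilithio dianion 21 (not isolated)
Conditions: 17, LiN(i-Pr)2 (2.1 equiv), THF, −78 → 0 °C; then 11, 0 °C → rt; AcOH, pH 4 work-up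
Reagents that add atoms: none
Why: Horner–Wadsworth–Emmons olefination through the phosphonoacetic acid dianion gives the trisubstituted acrylic acid with CO2H trans to the cyclopropyl group, which places C7 cis to C11 for ring closure and leaves the existing stereocentres untouched.

Step 14
Reactants: 22 (2E)-3-{(1R,3S)-2,2-dimethyl-3-[(1S)-3-methyl-1-(triethylsilyloxy)but-2-en-1-yl]cyclopropyl}-2-[3-(triethylsilyloxy)prop-1-en-2-yl]prop-2-enoic acid
Product: 23 (1R,6S,7S)-8,8-dimethyl-6-(triethylsilyloxy)-4-[(triethylsilyloxy)methyl]bicyclo[5.1.0]octa-2,4-diene-3-carboxylic acid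
Conditions: second-generation Grubbs catalyst RuCl2(=CHPh)(H2IMes)(PCy3) (10 mol %), toluene (2 mM), 80 °C
Reagents that add atoms: none
Why: Ring-closing metathesis between the isobutenyl group and the 1,1-disubstituted diene terminus, driven by loss of 2-methylpropene, forms the C7=C8 bond and closes the seven-membered ring as a cis,cis-1,3-diene.

Step 15
Reactants: 23 (1R,6S,7S)-8,8-dimethyl-6-(triethylsilyloxy)-4-[(triethylsilyloxy)methyl]bicyclo[5.1.0]octa-2,4-diene-3-carboxylic acid; 20 tetrabutylammonium (E)-3-oxoprop-1-en-1-olate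
Product: 25 (3R,4R,9S,10S,11R)-cis-fused formyl enol lactone [O1-C2(=O); C5(CHO)=C6; C7(CH2OSiEt3)=C8; C9-OSiEt3], via mixed pivalic anhydride 24 (not isolated)
Conditions: t-BuCOCl, i-Pr2NEt, CH2Cl2, 0 °C; then 20, 3,4-dihydro-2H-pyrimido[2,1-b]benzothiazole (DHPB, 20 mol %), 0 °C → rt
Reagents that add atoms: none
Why: Isothiourea-catalysed Michael addition–lactonization through the α,β-unsaturated acyl ammonium, in which the enolate carbon attacks C4 on the ring face opposite the CMe2 bridge (sets C4) and C3 is protonated anti to the new substituent and locked by enol lactonization as the cis-fused lactone (sets C3).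

Step 16
Reactants: 25 (3R,4R,9S,10S,11R)-cis-fused formyl enol lactone
Product: 27 (2S,3R,4R,9S,10S,11R)-diacetate bis(triethylsilyl) ether [C2-OAc; C5'-OAc; C9-OSiEt3; C7'-OSiEt3], via bis-aluminium alkoxide 26 (not isolated)
Conditions: i-Bu2AlH (2.2 equiv), CH2Cl2, −78 °C; then pyridine, DMAP, Ac2O, −78 → −20 °C; aq. potassium sodium tartrate
Reagents that add atoms: acetic anhydride CC(=O)OC(C)=O
Why: Reductive acetylation in which hydride reduces the formyl group and adds to the lactone carbonyl from the convex face (the side of H3/H4), and both aluminium alkoxides are acetylated in situ before the hemiacetal can open, giving the C2 acetate on the concave face (2S) together with the C5' acetate.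

Step 17
Reactants: 27 (2S,3R,4R,9S,10S,11R)-diacetate bis(triethylsilyl) ether
Product: 28 CNP0263020.2 [(2S,3R,4R,10S,11R); C2-OAc; C5'-OAc; C7-CHO; C9=O]
Conditions: IBX (6 equiv), DMSO, rt
Reagents that add atoms: none
Why: IBX-mediated oxidative desilylation cleaves both allylic triethylsilyl ethers and oxidises them in one operation to the C9 enone and the C7' enal, erasing the C9 centre and leaving the acetal acetate, enol ether and the other stereocentres untouched.

**Compound list**
1 | 3-methylbut-2-enal | CC(C)=CC=O | starting material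
2 | (2-methylprop-1-en-1-yl)magnesium bromide | CC(C)=C[Mg]Br | starting material
3 | 2,6-dimethylhepta-2,5-dien-4-ol | CC(C)=CC(O)C=C(C)C | intermediate
4 | diketene (4-methylideneoxetan-2-one) | C=C1CC(=O)O1 | starting material
5 | 2,6-dimethylhepta-2,5-dien-4-yl 3-oxobutanoate | CC(=O)CC(=O)OC(C=C(C)C)C=C(C)C | intermediate
6 | 2,6-dimethylhepta-2,5-dien-4-yl 2-diazo-3-oxobutanoate (not isolated) | CC(=O)C(=[N+]=[N-])C(=O)OC(C=C(C)C)C=C(C)C | intermediate
7 | 2,6-dimethylhepta-2,5-dien-4-yl diazoacetate | [N-]=[N+]=CC(=O)OC(C=C(C)C)C=C(C)C | intermediate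
8 | (1R,4S,5S)-6,6-dimethyl-4-(2-methylprop-1-en-1-yl)-3-oxabicyclo[3.1.0]hexan-2-one | O=C1O[C@@H](C=C(C)C)[C@H]2[C@@H]1C2(C)C | intermediate
9 | chloromagnesium alkoxide of (1R,3S)-3-[(1S)-1-hydroxy-3-methylbut-2-en-1-yl]-N-methoxy-N,2,2-trimethylcyclopropane-1-carboxamide (not isolated) | CON(C)C(=O)[C@@H]1[C@H]([C@@H](O[Mg]Cl)C=C(C)C)C1(C)C | intermediate
10 | (1R,3S)-N-methoxy-N,2,2-trimethyl-3-[(1S)-3-methyl-1-(triethylsilyloxy)but-2-en-1-yl]cyclopropane-1-carboxamide | CON(C)C(=O)[C@@H]1[C@H]([C@@H](O[Si](CC)(CC)CC)C=C(C)C)C1(C)C | intermediate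
11 | (1R,3S)-2,2-dimethyl-3-[(1S)-3-methyl-1-(triethylsilyloxy)but-2-en-1-yl]cyclopropane-1-carbaldehyde | O=C[C@@H]1[C@H]([C@@H](O[Si](CC)(CC)CC)C=C(C)C)C1(C)C | intermediate
12 | 2-methylidenepropane-1,3-diol | C=C(CO)CO | starting material
13 | 2-[(triethylsilyloxy)methyl]prop-2-en-1-ol | C=C(CO)CO[Si](CC)(CC)CC | intermediate
14 | [2-(bromomethyl)prop-2-en-1-yl]oxy(triethyl)silane | C=C(CBr)CO[Si](CC)(CC)CC | intermediate
15 | diethyl {2-[(triethylsilyloxy)methyl]prop-2-en-1-yl}phosphonate | C=C(CP(=O)(OCC)OCC)CO[Si](CC)(CC)CC | intermediate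
16 | α-lithio derivative of 15 (not isolated) | [Li+].C=C(CO[Si](CC)(CC)CC)[CH-]P(=O)(OCC)OCC | intermediate
17 | 2-(diethoxyphosphoryl)-3-[(triethylsilyloxy)methyl]but-3-enoic acid (racemic) | C=C(CO[Si](CC)(CC)CC)C(C(=O)O)P(=O)(OCC)OCC | intermediate
18 | (E)-3-(dimethylamino)prop-2-enal | CN(C)/C=C/C=O | starting material
19 | sodium (E)-3-oxoprop-1-en-1-olate | [Na+].[O-]/C=C/C=O | intermediate
20 | tetrabutylammonium (E)-3-oxoprop-1-en-1-olate | CCCC[N+](CCCC)(CCCC)CCCC.[O-]/C=C/C=O | intermediate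
21 | dilithio dianion of 17 (not isolated) | [Li+].[Li+].[O-]C(=O)[C-](C(=C)CO[Si](CC)(CC)CC)P(=O)(OCC)OCC | intermediate
22 | (2E)-3-{(1R,3S)-2,2-dimethyl-3-[(1S)-3-methyl-1-(triethylsilyloxy)but-2-en-1-yl]cyclopropyl}-2-[3-(triethylsilyloxy)prop-1-en-2-yl]prop-2-enoic acid | OC(=O)/C(C(=C)CO[Si](CC)(CC)CC)=C/[C@@H]1[C@H]([C@@H](O[Si](CC)(CC)CC)C=C(C)C)C1(C)C | intermediate
23 | (1R,6S,7S)-8,8-dimethyl-6-(triethylsilyloxy)-4-[(triethylsilyloxy)methyl]bicyclo[5.1.0]octa-2,4-diene-3-carboxylic acid | OC(=O)C1=C[C@@H]2[C@H]([C@@H](O[Si](CC)(CC)CC)C=C1CO[Si](CC)(CC)CC)C2(C)C | intermediate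
24 | mixed pivalic anhydride of 23 (not isolated) | CC(C)(C)C(=O)OC(=O)C1=C[C@@H]2[C@H]([C@@H](O[Si](CC)(CC)CC)C=C1CO[Si](CC)(CC)CC)C2(C)C | intermediate
25 | (3R,4R,9S,10S,11R)-cis-fused formyl enol lactone [O1-C2(=O); C5(CHO)=C6; C7(CH2OSiEt3)=C8; C9-OSiEt3; H3/H4 cis] | O=CC1=COC(=O)[C@H]2C(CO[Si](CC)(CC)CC)=C[C@H](O[Si](CC)(CC)CC)[C@H]3[C@@H]([C@@H]12)C3(C)C | intermediate
26 | bis(diisobutylaluminium) alkoxide of the C2 lactol and C5' alcohol (not isolated) | CC(C)C[Al](CC(C)C)OCC1=CO[C@@H](O[Al](CC(C)C)CC(C)C)[C@H]2C(CO[Si](CC)(CC)CC)=C[C@H](O[Si](CC)(CC)CC)[C@H]3[C@@H]([C@@H]12)C3(C)C | intermediate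
27 | (2S,3R,4R,9S,10S,11R)-diacetate bis(triethylsilyl) ether [C2-OAc; C5'-OAc; C9-OSiEt3; C7'-OSiEt3] | CC(=O)OCC1=CO[C@@H](OC(C)=O)[C@H]2C(CO[Si](CC)(CC)CC)=C[C@H](O[Si](CC)(CC)CC)[C@H]3[C@@H]([C@@H]12)C3(C)C | intermediate
28 | CNP0263020.2, (2S,3R,4R,10S,11R) | CC(=O)OCC1=CO[C@@H](OC(C)=O)[C@H]2C(C=O)=CC(=O)[C@H]3[C@@H]([C@@H]12)C3(C)C | target

**Totals**
Total step count: 17 (fragment A 6, fragment B 4, fragment C 2, union and endgame 5).
Longest linear sequence: 11 steps (steps 1–6, then 13–17).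

**Three steps most likely to fail**

Step 15 (annulation). The enolate is weakly nucleophilic, the acyl ammonium is α-branched, and C3 could epimerise or the C7=C8 bond could drift into conjugation under base. The fallback sets out from 23 and comes back at 25. Oxalyl chloride with catalytic DMF converts 23 into the acid chloride F5. A stoichiometric enaminone annulation with 18 (2,6-lutidine, CH2Cl2, 0 °C → rt) then adds the enaminone α-carbon to C4 and acylates its oxygen, giving the pyranone iminium chloride F6. Aqueous NaOAc hydrolyses this to 25.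

Step 14 (ring-closing metathesis). Both partners are hindered and the trisubstituted isobutenyl group may not turn over. The fallback sets out from 10 and comes back at 23. Ozonolysis of the isobutenyl group of 10 (O3, CH2Cl2, −78 °C; Me2S) gives the α-silyloxy aldehyde F1. Wittig methylenation (Ph3P=CH2, THF) gives the vinyl amide F2, and i-Bu2AlH gives the vinyl aldehyde F3. Olefination with 17 as in step 13 gives the triene acid F4, whose ring closure now engages a monosubstituted alkene, releases ethene and delivers 23.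

Step 16 (reductive acetylation). The enol-lactone tetrahedral intermediate may collapse before trapping, causing over-reduction or loss of the C2 configuration. The fallback sets out from 25 and comes back at 27. i-Bu2AlH followed by aqueous work-up gives the lactol diol F7 as an anomer mixture. Ac2O, pyridine and DMAP then give 27 together with its C2-epimeric diacetate F8, which is separated by chromatography. F8 is recycled by selective anomeric deacetylation (N2H4·AcOH, DMF) to the lactol monoacetate F9, followed by re-acetylation.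

**Further compounds**
F1 | step 14 | (1R,3S)-N-methoxy-N,2,2-trimethyl-3-[(1R)-2-oxo-1-(triethylsilyloxy)ethyl]cyclopropane-1-carboxamide | CON(C)C(=O)[C@@H]1[C@H]([C@@H](O[Si](CC)(CC)CC)C=O)C1(C)C
F2 | step 14 | (1R,3S)-N-methoxy-N,2,2-trimethyl-3-[(1S)-1-(triethylsilyloxy)prop-2-en-1-yl]cyclopropane-1-carboxamide | CON(C)C(=O)[C@@H]1[C@H]([C@@H](O[Si](CC)(CC)CC)C=C)C1(C)C
F3 | step 14 | (1R,3S)-2,2-dimethyl-3-[(1S)-1-(triethylsilyloxy)prop-2-en-1-yl]cyclopropane-1-carbaldehyde | O=C[C@@H]1[C@H]([C@@H](O[Si](CC)(CC)CC)C=C)C1(C)C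
F4 | step 14 | (2E)-3-{(1R,3S)-2,2-dimethyl-3-[(1S)-1-(triethylsilyloxy)prop-2-en-1-yl]cyclopropyl}-2-[3-(triethylsilyloxy)prop-1-en-2-yl]prop-2-enoic acid | OC(=O)/C(C(=C)CO[Si](CC)(CC)CC)=C/[C@@H]1[C@H]([C@@H](O[Si](CC)(CC)CC)C=C)C1(C)C
F5 | step 15 | (1R,6S,7S)-8,8-dimethyl-6-(triethylsilyloxy)-4-[(triethylsilyloxy)methyl]bicyclo[5.1.0]octa-2,4-diene-3-carbonyl chloride | O=C(Cl)C1=C[C@@H]2[C@H]([C@@H](O[Si](CC)(CC)CC)C=C1CO[Si](CC)(CC)CC)C2(C)C
F6 | step 15 | C5'-dimethyliminium chloride of enol lactone 25 | C[N+](C)=CC1=COC(=O)[C@H]2C(CO[Si](CC)(CC)CC)=C[C@H](O[Si](CC)(CC)CC)[C@H]3[C@@H]([C@@H]12)C3(C)C.[Cl-]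
F7 | step 16 | C2 lactol C5' alcohol of the bis(triethylsilyl) ether (anomer mixture) | OCC1=COC(O)[C@H]2C(CO[Si](CC)(CC)CC)=C[C@H](O[Si](CC)(CC)CC)[C@H]3[C@@H]([C@@H]12)C3(C)C
F8 | step 16 | C2 epimer of 27 (2R) | CC(=O)OCC1=CO[C@H](OC(C)=O)[C@H]2C(CO[Si](CC)(CC)CC)=C[C@H](O[Si](CC)(CC)CC)[C@H]3[C@@H]([C@@H]12)C3(C)C
F9 | step 16 | C2 lactol C5' monoacetate (anomer mixture) | CC(=O)OCC1=COC(O)[C@H]2C(CO[Si](CC)(CC)CC)=C[C@H](O[Si](CC)(CC)CC)[C@H]3[C@@H]([C@@H]12)C3(C)C
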